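The data were generated by integration from invented constants, and the scatter is random.

In the alder run, 0.38 M of partner on 0.20 M of substrate at 40 °C had left 4.6% of substrate and made 49.2% of target at the last reading, so side product holds the remaining 46.2%.

alder run (percent of the substrate charged)

| time / s | target / % | substrate / % |
|---|---|---|
| 10.0 | 33.6 | 43.2 |
| 20.0 | 42.5 | 20.6 |
| 25.0 | 43.5 | 13.9 |
| 40.0 | 49.2 | 4.6 |

(scatter of a reading: 1 percentage point)

all flasks: substrate 0.20 M

|  | partner | temperature | remark | time |
|---|---|---|---|---|
| alder | 0.38 M | 40 °C | run made earlier |  |
| Saturday's | 0.190 M |  | at 40 °C until 1.5 min, from then on at 10 °C | 3.0 min |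
| Tuesday's | 0.190 M | 40 °C |  | 3.0 min |
| Thursday's | 0.190 M | 10 °C |  | 3.0 min |
| Wednesday's | 0.190 M | 25 °C |  | 3.0 min |

- target is meant together with its crystals
- solid, in amounts per volume of the solution: crystals
- reactions considered so far: substrate + partner -> target; substrate -> side product; crystals <-> target; partner -> decomposed reagent
- the earlier runs do not show what temperature does; that part of a forecast is a guess

- the best flask by amount of target, in percent of the substrate charged; "all alike" if 1.5 percentage points covers them all (Saturday's / Tuesday's / Thursday's / Wednesday's / all alike)
- amount of target at the end, in percent of the substrate charged, Saturday's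
- amount of target at the end, in percent of the substrate charged, Tuesday's
- amount of target at the end, in percent of the substrate charged, Thursday's
- amount of target at the end, in percent of the substrate charged, Wednesday's

Substrate has two exits, and only the exit to target needs partner, so the ratio of side product to target should vary inversely with partner. That suggests a crossing concentration, the partner level at which both exits run equally fast. The side-to-target ratio of 0.939, taken at the alder run's mean partner of 0.331 M, reads it as 0.311 M.

The dimensionless number is partner over this concentration, a selectivity factor, and the share of reacted substrate becoming target is that number over one plus itself. In Tuesday's, the charge of 0.190 M gives 0.612 and a share of 38.0%. The correction is the partner that target consumes: the mean falls to 0.152 M, the number to 0.489, and my reckoning for Tuesday's to 32.9%.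

The number gives the split, not the clock. The alder decay and this split give substrate, in Tuesday's and in Saturday's warm stretch, a reckoned lifetime of 18.0 s at 40 °C. Saturday's stays warm until 1.5 min, longer than that lifetime, so the reckoning leaves about 0.674% of its substrate at the change, and Saturday's should match Tuesday's. For Wednesday's and Thursday's one number is not enough: the earlier runs do not show what temperature does to split or clock, so that part remains a guess.

The forecast gives 33% for Saturday's, 33% for Tuesday's, 32% for Wednesday's and 22% for Thursday's, and names Tuesday's as best. Its ground at the cold end reads “Thursday's stays low unless selectivity improves”.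

The flasks give 31.1% in Saturday's, 31.1% in Tuesday's, 35.3% in Wednesday's and 23.7% in Thursday's, so Wednesday's is best, by 4.2 percentage points over Tuesday's, more than the margin.

    substrate + partner → target (k = 2.60 M⁻¹ min⁻¹, Ea = 63.0 kJ mol⁻¹)
    substrate → side product (k = 0.560 min⁻¹, Ea = 75.0 kJ mol⁻¹)
    crystals ⇌ target, rate k3*(cs3 - [target]) while solid is left; crystals form when [target] > cs3 (solubility = 21.0 mM, k = 8.80 min⁻¹)
    partner → decomposed reagent (k = 0.130 min⁻¹, Ea = 93.0 kJ mol⁻¹)
    (constants at 25 °C)

Wednesday's started with a side-to-target rate ratio of 1.1, which puts its crossing concentration at 25 °C at 0.215 M, below the 0.311 M read, with the scatter of the alder readings, at 40 °C. The neighbour of Wednesday's with 0.76 M of partner has, after the same correction for partner taken up by target, a mean partner of 0.682 M, so a number of 3.17 and a reckoned share of 76.0%, and that neighbour holds 74.6% of target at the end.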